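**Plan**
- Retrosynthetic cuts: first the three MOM ethers, then the diaryl ether bond between the ring B oxygen and C4 of ring A (Ullmann coupling of a ring A iodide with a ring B phenol). In each half the C5–C6 bond is cut next (Negishi coupling with the (E)-alkenyl iodide from 6-methylhept-5-en-2-one), and last the C1=C2 and C4=C5 bonds, which lead back to a 3-aryl-3-methylcyclopropene and butyl vinyl ether.
- Enabling feature: each quaternary C3 carries, besides CH3 and its arene (ring A or ring B), the vinyl group C1=C2 and the C4–C5 arm. These two two-carbon branches are the two sp2 ring carbons of a cyclopropene whose third ring carbon is C3, so ring-opening metathesis with a vinyl ether sets free both branches at once and leaves C5 as a masked aldehyde.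
- Forward order: no ring is formed. Each acetophenone is taken to the isopropenylarene, the cyclopropene, the ring-opened diene and the C5 iodide, and the chain is then attached. Ortho-lithiation next to OMOM gives the iodide (ring A) or the phenol (ring B), followed by C–O coupling and deprotection.
- Stereochemistry: C3 (R) of ring A and C3 (S) of ring B come from the two antipodes of one stereogenic-at-molybdenum catalyst in the desymmetrising ring opening. Both 6E alkenes come from syn-carboalumination of an alkyne and stereoretentive cross-coupling.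

Key step: step 8

Assumption: the catalyst enantiomer that serves the ring A series is fixed in a test run, and its antipode is taken to serve the ring B series.
Remark: only MOM ethers are used, because aryl silyl ethers would not survive 50% NaOH or KOtBu/DMSO. The ether oxygen is brought in on ring B, so ring A carries one oxygen until the coupling.

**Chain fragment**

Step 1
Reactants: 1 6-methylhept-5-en-2-one
Product: 3 6-methylhept-5-en-1-yne, via enol phosphate 2 (not isolated)
Conditions: LDA (1.05 equiv), THF, −78 °C; ClP(O)(OEt)2, −78 °C → rt; LDA (2.3 equiv), THF, −78 °C → rt; H2O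
Reagents that add atoms: none
Why: Kinetic deprotonation at the CH3 group gives the terminal enolate, O-phosphorylation gives the enol phosphate, and LDA-induced β-elimination of diethyl phosphate (methyl ketone to terminal alkyne conversion) should give the alkyne, the remote trisubstituted alkene being inert.

Step 2
Reactants: 3 6-methylhept-5-en-1-yne
Product: 5 (E)-1-iodo-2,6-dimethylhepta-1,5-diene, via alkenylalane 4 (not isolated)
Conditions: Me3Al (2 equiv), Cp2ZrCl2 (0.25 equiv), CH2Cl2, 0 °C → rt; I2, THF, −30 → 0 °C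
Reagents that add atoms: trimethylaluminium, C[Al](C)C; iodine, [I][I]
Why: Zirconium-catalysed syn-carboalumination of the terminal alkyne (Negishi carboalumination) puts CH3 on the internal and Al on the terminal carbon, and iodinolysis of the C–Al bond with retention should give the (E)-iodide only.

**Ring A series**

Step 3
Reactants: 6 3-hydroxyacetophenone
Product: 7 1-[3-(methoxymethoxy)phenyl]ethanone
Conditions: MOMCl, iPr2NEt, CH2Cl2, 0 °C → rt
Reagents that add atoms: chloromethyl methyl ether, COCCl
Why: O-alkylation of the phenol with the reactive α-chloro ether (MOM protection) is standard and gives an acetal that is stable to all the basic and organometallic steps ahead.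

Step 4
Reactants: 7 1-[3-(methoxymethoxy)phenyl]ethanone
Product: 8 1-(methoxymethoxy)-3-(prop-1-en-2-yl)benzene
Conditions: Ph3PCH3Br, KOtBu, THF, 0 °C → rt
Reagents that add atoms: methyltriphenylphosphonium bromide, C[P+](c1ccccc1)(c1ccccc1)c1ccccc1.[Br-]
Why: Wittig methylenation of an aryl methyl ketone with the unstabilised ylide reliably gives the 1,1-disubstituted alkene.

Step 5
Reactants: 8 1-(methoxymethoxy)-3-(prop-1-en-2-yl)benzene
Product: 9 1-(2,2-dibromo-1-methylcyclopropyl)-3-(methoxymethoxy)benzene (racemic)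
Conditions: CHBr3, 50% aq NaOH, BnEt3NCl (cat.), CH2Cl2, rt
Reagents that add atoms: bromoform, BrC(Br)Br
Why: Phase-transfer generation of dibromocarbene and its [2+1] cycloaddition to the electron-rich α-methylstyrene is a standard route to gem-dibromocyclopropanes, and the MOM acetal is stable to aqueous hydroxide.

Step 6
Reactants: 9 1-(2,2-dibromo-1-methylcyclopropyl)-3-(methoxymethoxy)benzene
Product: 10 1-(2-bromo-1-methylcyclopropyl)-3-(methoxymethoxy)benzene (racemic, cis/trans mixture)
Conditions: EtMgBr (1.3 equiv), Ti(OiPr)4 (5 mol %), Et2O, rt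
Reagents that add atoms: none
Why: Titanium-catalysed hydrodebromination with ethylmagnesium bromide as hydride source stops cleanly at the monobromide; both diastereomers are usable because each has a β-hydrogen on the ring CH2.

Step 7
Reactants: 10 1-(2-bromo-1-methylcyclopropyl)-3-(methoxymethoxy)benzene
Product: 11 1-(methoxymethoxy)-3-(1-methylcycloprop-2-en-1-yl)benzene
Conditions: KOtBu, DMSO, rt
Reagents that add atoms: none
Why: Base-induced 1,2-elimination of HBr from a bromocyclopropane gives the cyclopropene, which is isolable because its quaternary C3 has no hydrogen for ene dimerisation or isomerisation.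

Step 8
Reactants: 11 1-(methoxymethoxy)-3-(1-methylcycloprop-2-en-1-yl)benzene; 12 butyl vinyl ether
Product: 13 1-[(1Z,3S)-1-butoxy-3-methylpenta-1,4-dien-3-yl]-3-(methoxymethoxy)benzene
Conditions: Mo(NAd)(CHCMe2Ph)(2,5-Me2C4H2N)(OAr*) (3 mol %, made in situ from Mo(NAd)(CHCMe2Ph)(2,5-Me2C4H2N)2 and HOAr* of the enantiomeric series that gives (3S)-13), 12 (5 equiv), C6H6, 22 °C, N2; Ad = 1-adamantyl, HOAr* = 3,3'-dibromo-2'-(tert-butyldimethylsilyloxy)-5,5',6,6',7,7',8,8'-octahydro-1,1'-binaphthalen-2-ol
Reagents that add atoms: none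
Why: The alkoxyalkylidene Mo=CH(OBu) of hexavalent molybdenum formed on initiation should add across the strained C=C of 11 in a [2+2] step, and the metallacyclobutane should open irreversibly to the enol ether arm C4=C5 and a new alkylidene at C2, which a second molecule of 12 caps as the vinyl group C1=C2 while regenerating Mo=CH(OBu). The closest known reaction type is the catalytic enantioselective ring-opening/cross-metathesis of 3-aryl-3-methylcyclopropenes with enol ethers under stereogenic-at-molybdenum monoaryloxide pyrrolide complexes. No ring is closed; the three-membered ring is opened and two skeletal C=C bonds are formed. The C3 stereocentre is controlled by the catalyst: the stereogenic metal centre, with its small adamantylimido and large chiral aryloxide ligands, decides which of the two enantiotopic olefinic carbons bonds to molybdenum, approach being expected on the methyl face away from the arene. The step needs selection between the enantiotopic termini and freedom from oligomerisation or secondary metathesis; the aryl/methyl size difference at C3 serves the first, and the excess of 12 together with shielding of both product alkenes by the adjacent quaternary carbon serves the second. The Z/E ratio of the enol ether is of no consequence, since the next step hydrolyses it, and the (S) descriptor of 13 becomes (R) after hydrolysis only through a change of priorities.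

Step 9
Reactants: 13 1-[(1Z,3S)-1-butoxy-3-methylpenta-1,4-dien-3-yl]-3-(methoxymethoxy)benzene
Product: 15 (3R)-3-[3-(methoxymethoxy)phenyl]-3-methylpent-4-en-1-ol, via aldehyde 14 (not isolated)
Conditions: 1 M aq HCl, THF, 0 °C; then NaHCO3, NaBH4, MeOH, 0 °C
Reagents that add atoms: water, O
Why: Acid-catalysed enol ether hydrolysis (C4 protonation, hydration of the oxocarbenium ion at C5, loss of butanol) is much faster than cleavage of an aryl MOM acetal, and borohydride reduction of the aldehyde in the same flask should give the primary alcohol with the quaternary C3 untouched.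

Step 10
Reactants: 15 (3R)-3-[3-(methoxymethoxy)phenyl]-3-methylpent-4-en-1-ol
Product: 16 1-[(3R)-5-iodo-3-methylpent-1-en-3-yl]-3-(methoxymethoxy)benzene
Conditions: I2, PPh3, imidazole, CH2Cl2, 0 °C → rt
Reagents that add atoms: iodine, [I][I]
Why: Appel-type iodination of a primary alcohol proceeds by SN2 displacement of the alkoxyphosphonium ion and leaves the vinyl group and the MOM ether intact.

Step 11
Reactants: 16 1-[(3R)-5-iodo-3-methylpent-1-en-3-yl]-3-(methoxymethoxy)benzene; 5 (E)-1-iodo-2,6-dimethylhepta-1,5-diene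
Product: 18 1-(methoxymethoxy)-3-[(3R,6E)-3,7,11-trimethyldodeca-1,6,10-trien-3-yl]benzene, via alkylzinc iodide 17 (not isolated)
Conditions: Zn dust (activated with BrCH2CH2Br, Me3SiCl), THF, 40 °C; then 5, Pd(PPh3)4 (5 mol %), THF, rt
Reagents that add atoms: none
Why: Zinc inserts into the primary C–I bond and the alkylzinc iodide should undergo Negishi coupling at zerovalent palladium with retention of the alkene geometry, forming C5–C6; a pent-4-enyl organometallic has no easy cyclisation path.

Step 12
Reactants: 18 1-(methoxymethoxy)-3-[(3R,6E)-3,7,11-trimethyldodeca-1,6,10-trien-3-yl]benzene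
Product: 20 1-iodo-2-(methoxymethoxy)-4-[(3R,6E)-3,7,11-trimethyldodeca-1,6,10-trien-3-yl]benzene, via aryllithium 19 (not isolated)
Conditions: n-BuLi (1.3 equiv), THF, 0 °C; ICH2CH2I, −78 °C → rt
Reagents that add atoms: 1,2-diiodoethane, ICCI
Why: Directed ortho-metalation by the OMOM group should occur only para to the side chain, because the other ortho position is blocked by the quaternary carbon, and the aryllithium is iodinated with loss of ethene; isolated alkenes are inert to n-BuLi at 0 °C.

**Ring B series**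

Step 13
Reactants: 21 3,4-dihydroxyacetophenone
Product: 22 1-[3,4-bis(methoxymethoxy)phenyl]ethanone
Conditions: MOMCl (2.5 equiv), iPr2NEt, CH2Cl2, 0 °C → rt
Reagents that add atoms: chloromethyl methyl ether, COCCl
Why: Double O-alkylation of the catechol (MOM protection) gives two acetals that later act as ortho-directing groups.

Step 14
Reactants: 22 1-[3,4-bis(methoxymethoxy)phenyl]ethanone
Product: 23 1,2-bis(methoxymethoxy)-4-(prop-1-en-2-yl)benzene
Conditions: Ph3PCH3Br, KOtBu, THF, 0 °C → rt
Reagents that add atoms: methyltriphenylphosphonium bromide, C[P+](c1ccccc1)(c1ccccc1)c1ccccc1.[Br-]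
Why: Wittig methylenation of the aryl methyl ketone, as in step 4.

Step 15
Reactants: 23 1,2-bis(methoxymethoxy)-4-(prop-1-en-2-yl)benzene
Product: 24 4-(2,2-dibromo-1-methylcyclopropyl)-1,2-bis(methoxymethoxy)benzene (racemic)
Conditions: CHBr3, 50% aq NaOH, BnEt3NCl (cat.), CH2Cl2, rt
Reagents that add atoms: bromoform, BrC(Br)Br
Why: Phase-transfer dibromocarbene [2+1] cycloaddition to the styrene, as in step 5.

Step 16
Reactants: 24 4-(2,2-dibromo-1-methylcyclopropyl)-1,2-bis(methoxymethoxy)benzene
Product: 25 4-(2-bromo-1-methylcyclopropyl)-1,2-bis(methoxymethoxy)benzene (racemic, cis/trans mixture)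
Conditions: EtMgBr (1.3 equiv), Ti(OiPr)4 (5 mol %), Et2O, rt
Reagents that add atoms: none
Why: Titanium-catalysed monohydrodebromination of the gem-dibromide, as in step 6.

Step 17
Reactants: 25 4-(2-bromo-1-methylcyclopropyl)-1,2-bis(methoxymethoxy)benzene
Product: 26 1,2-bis(methoxymethoxy)-4-(1-methylcycloprop-2-en-1-yl)benzene
Conditions: KOtBu, DMSO, rt
Reagents that add atoms: none
Why: Base-induced 1,2-elimination of HBr to the 3,3-disubstituted cyclopropene, as in step 7.

Step 18
Reactants: 26 1,2-bis(methoxymethoxy)-4-(1-methylcycloprop-2-en-1-yl)benzene; 12 butyl vinyl ether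
Product: 27 4-[(1Z,3R)-1-butoxy-3-methylpenta-1,4-dien-3-yl]-1,2-bis(methoxymethoxy)benzene
Conditions: Mo(NAd)(CHCMe2Ph)(2,5-Me2C4H2N)(OAr*) (3 mol %, made in situ as in step 8 from HOAr* of the enantiomeric series that gives (3R)-27), 12 (5 equiv), C6H6, 22 °C, N2
Reagents that add atoms: none
Why: The same enantioselective ring-opening/cross-metathesis as in step 8, run with the mirror-image catalyst, should select the other enantiotopic olefinic carbon and so give the antipodal arrangement at C3.

Step 19
Reactants: 27 4-[(1Z,3R)-1-butoxy-3-methylpenta-1,4-dien-3-yl]-1,2-bis(methoxymethoxy)benzene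
Product: 29 (3S)-3-[3,4-bis(methoxymethoxy)phenyl]-3-methylpent-4-en-1-ol, via aldehyde 28 (not isolated)
Conditions: 1 M aq HCl, THF, 0 °C; then NaHCO3, NaBH4, MeOH, 0 °C
Reagents that add atoms: water, O
Why: Enol ether hydrolysis followed by borohydride reduction in one flask, as in step 9.

Step 20
Reactants: 29 (3S)-3-[3,4-bis(methoxymethoxy)phenyl]-3-methylpent-4-en-1-ol
Product: 30 4-[(3S)-5-iodo-3-methylpent-1-en-3-yl]-1,2-bis(methoxymethoxy)benzene
Conditions: I2, PPh3, imidazole, CH2Cl2, 0 °C → rt
Reagents that add atoms: iodine, [I][I]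
Why: Appel-type iodination of the primary alcohol, as in step 10.

Step 21
Reactants: 30 4-[(3S)-5-iodo-3-methylpent-1-en-3-yl]-1,2-bis(methoxymethoxy)benzene; 5 (E)-1-iodo-2,6-dimethylhepta-1,5-diene
Product: 32 1,2-bis(methoxymethoxy)-4-[(3S,6E)-3,7,11-trimethyldodeca-1,6,10-trien-3-yl]benzene, via alkylzinc iodide 31 (not isolated)
Conditions: Zn dust (activated with BrCH2CH2Br, Me3SiCl), THF, 40 °C; then 5, Pd(PPh3)4 (5 mol %), THF, rt
Reagents that add atoms: none
Why: Zinc insertion and stereoretentive Negishi coupling form C5–C6, as in step 11.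

Step 22
Reactants: 32 1,2-bis(methoxymethoxy)-4-[(3S,6E)-3,7,11-trimethyldodeca-1,6,10-trien-3-yl]benzene
Product: 35 2,3-bis(methoxymethoxy)-5-[(3S,6E)-3,7,11-trimethyldodeca-1,6,10-trien-3-yl]phenol, via aryllithium 33 (not isolated), via dimethyl arylboronate 34 (not isolated)
Conditions: n-BuLi (1.3 equiv), THF, 0 °C; B(OMe)3, −78 °C → rt; 30% H2O2, aq NaOH, 0 °C → rt
Reagents that add atoms: hydrogen peroxide, OO
Why: Directed ortho-metalation should take place next to the OMOM group para to the side chain, the position between the other OMOM group and the quaternary carbon being blocked; borylation and oxidative 1,2-aryl migration from boron to oxygen then give the phenol without epoxidising the unactivated alkenes.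

**Union and deprotection**

Step 23
Reactants: 20 1-iodo-2-(methoxymethoxy)-4-[(3R,6E)-3,7,11-trimethyldodeca-1,6,10-trien-3-yl]benzene; 35 2,3-bis(methoxymethoxy)-5-[(3S,6E)-3,7,11-trimethyldodeca-1,6,10-trien-3-yl]phenol
Product: 36 1,2-bis(methoxymethoxy)-3-{2-(methoxymethoxy)-4-[(3R,6E)-3,7,11-trimethyldodeca-1,6,10-trien-3-yl]phenoxy}-5-[(3S,6E)-3,7,11-trimethyldodeca-1,6,10-trien-3-yl]benzene
Conditions: copper iodide CuI (10 mol %), picolinic acid (20 mol %), K3PO4 (2 equiv), DMSO, 90 °C, Ar
Reagents that add atoms: none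
Why: Ullmann-type diaryl ether synthesis with a monovalent copper/picolinate catalyst is established for ortho-substituted aryl iodides and ortho-substituted phenols, and alkenes and MOM acetals are inert to phosphate base at this temperature.

Step 24
Reactants: 36 1,2-bis(methoxymethoxy)-3-{2-(methoxymethoxy)-4-[(3R,6E)-3,7,11-trimethyldodeca-1,6,10-trien-3-yl]phenoxy}-5-[(3S,6E)-3,7,11-trimethyldodeca-1,6,10-trien-3-yl]benzene
Product: 37 3-{2-hydroxy-4-[(3R,6E)-3,7,11-trimethyldodeca-1,6,10-trien-3-yl]phenoxy}-5-[(3S,6E)-3,7,11-trimethyldodeca-1,6,10-trien-3-yl]benzene-1,2-diol (CNP0230356.1)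
Conditions: HCl (about 1 M, from AcCl), MeOH/THF, 0 °C → rt, degassed
Reagents that add atoms: none
Why: Acid-catalysed transacetalisation of the three aryl MOM ethers to methanol (MOM deprotection) should free the phenols under conditions mild enough for the trisubstituted alkenes, and the quaternary stereocentres cannot epimerise.

**Compound list**
1 | 6-methylhept-5-en-2-one | CC(=O)CCC=C(C)C | starting material
2 | diethyl 6-methylhepta-1,5-dien-2-yl phosphate | C=C(CCC=C(C)C)OP(=O)(OCC)OCC | intermediate
3 | 6-methylhept-5-en-1-yne | C#CCCC=C(C)C | intermediate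
4 | [(1E)-2,6-dimethylhepta-1,5-dien-1-yl]dimethylalane | C[Al](C)/C=C(\C)CCC=C(C)C | intermediate
5 | (E)-1-iodo-2,6-dimethylhepta-1,5-diene | I/C=C(\C)CCC=C(C)C | intermediate
6 | 3-hydroxyacetophenone | CC(=O)c1cccc(O)c1 | starting material
7 | 1-[3-(methoxymethoxy)phenyl]ethanone | CC(=O)c1cccc(OCOC)c1 | intermediate
8 | 1-(methoxymethoxy)-3-(prop-1-en-2-yl)benzene | CC(=C)c1cccc(OCOC)c1 | intermediate
9 | 1-(2,2-dibromo-1-methylcyclopropyl)-3-(methoxymethoxy)benzene, racemic | CC1(CC1(Br)Br)c1cccc(OCOC)c1 | intermediate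
10 | 1-(2-bromo-1-methylcyclopropyl)-3-(methoxymethoxy)benzene, racemic diastereomer mixture | CC1(CC1Br)c1cccc(OCOC)c1 | intermediate
11 | 1-(methoxymethoxy)-3-(1-methylcycloprop-2-en-1-yl)benzene | CC1(C=C1)c1cccc(OCOC)c1 | intermediate
12 | butyl vinyl ether | C=COCCCC | starting material
13 | 1-[(1Z,3S)-1-butoxy-3-methylpenta-1,4-dien-3-yl]-3-(methoxymethoxy)benzene | C=C[C@@](C)(/C=C\OCCCC)c1cccc(OCOC)c1 | intermediate
14 | (3R)-3-[3-(methoxymethoxy)phenyl]-3-methylpent-4-enal | C=C[C@@](C)(CC=O)c1cccc(OCOC)c1 | intermediate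
15 | (3R)-3-[3-(methoxymethoxy)phenyl]-3-methylpent-4-en-1-ol | C=C[C@@](C)(CCO)c1cccc(OCOC)c1 | intermediate
16 | 1-[(3R)-5-iodo-3-methylpent-1-en-3-yl]-3-(methoxymethoxy)benzene | C=C[C@@](C)(CCI)c1cccc(OCOC)c1 | intermediate
17 | {(3R)-3-[3-(methoxymethoxy)phenyl]-3-methylpent-4-en-1-yl}zinc iodide | C=C[C@@](C)(CC[Zn]I)c1cccc(OCOC)c1 | intermediate
18 | 1-(methoxymethoxy)-3-[(3R,6E)-3,7,11-trimethyldodeca-1,6,10-trien-3-yl]benzene | C=C[C@@](C)(CC/C=C(\C)CCC=C(C)C)c1cccc(OCOC)c1 | intermediate
19 | {2-(methoxymethoxy)-4-[(3R,6E)-3,7,11-trimethyldodeca-1,6,10-trien-3-yl]phenyl}lithium | C=C[C@@](C)(CC/C=C(\C)CCC=C(C)C)c1ccc([Li])c(OCOC)c1 | intermediate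
20 | 1-iodo-2-(methoxymethoxy)-4-[(3R,6E)-3,7,11-trimethyldodeca-1,6,10-trien-3-yl]benzene | C=C[C@@](C)(CC/C=C(\C)CCC=C(C)C)c1ccc(I)c(OCOC)c1 | intermediate
21 | 3,4-dihydroxyacetophenone | CC(=O)c1ccc(O)c(O)c1 | starting material
22 | 1-[3,4-bis(methoxymethoxy)phenyl]ethanone | CC(=O)c1ccc(OCOC)c(OCOC)c1 | intermediate
23 | 1,2-bis(methoxymethoxy)-4-(prop-1-en-2-yl)benzene | CC(=C)c1ccc(OCOC)c(OCOC)c1 | intermediate
24 | 4-(2,2-dibromo-1-methylcyclopropyl)-1,2-bis(methoxymethoxy)benzene, racemic | CC1(CC1(Br)Br)c1ccc(OCOC)c(OCOC)c1 | intermediate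
25 | 4-(2-bromo-1-methylcyclopropyl)-1,2-bis(methoxymethoxy)benzene, racemic diastereomer mixture | CC1(CC1Br)c1ccc(OCOC)c(OCOC)c1 | intermediate
26 | 1,2-bis(methoxymethoxy)-4-(1-methylcycloprop-2-en-1-yl)benzene | CC1(C=C1)c1ccc(OCOC)c(OCOC)c1 | intermediate
27 | 4-[(1Z,3R)-1-butoxy-3-methylpenta-1,4-dien-3-yl]-1,2-bis(methoxymethoxy)benzene | C=C[C@](C)(/C=C\OCCCC)c1ccc(OCOC)c(OCOC)c1 | intermediate
28 | (3S)-3-[3,4-bis(methoxymethoxy)phenyl]-3-methylpent-4-enal | C=C[C@](C)(CC=O)c1ccc(OCOC)c(OCOC)c1 | intermediate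
29 | (3S)-3-[3,4-bis(methoxymethoxy)phenyl]-3-methylpent-4-en-1-ol | C=C[C@](C)(CCO)c1ccc(OCOC)c(OCOC)c1 | intermediate
30 | 4-[(3S)-5-iodo-3-methylpent-1-en-3-yl]-1,2-bis(methoxymethoxy)benzene | C=C[C@](C)(CCI)c1ccc(OCOC)c(OCOC)c1 | intermediate
31 | {(3S)-3-[3,4-bis(methoxymethoxy)phenyl]-3-methylpent-4-en-1-yl}zinc iodide | C=C[C@](C)(CC[Zn]I)c1ccc(OCOC)c(OCOC)c1 | intermediate
32 | 1,2-bis(methoxymethoxy)-4-[(3S,6E)-3,7,11-trimethyldodeca-1,6,10-trien-3-yl]benzene | C=C[C@](C)(CC/C=C(\C)CCC=C(C)C)c1ccc(OCOC)c(OCOC)c1 | intermediate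
33 | {2,3-bis(methoxymethoxy)-5-[(3S,6E)-3,7,11-trimethyldodeca-1,6,10-trien-3-yl]phenyl}lithium | C=C[C@](C)(CC/C=C(\C)CCC=C(C)C)c1cc([Li])c(OCOC)c(OCOC)c1 | intermediate
34 | dimethyl {2,3-bis(methoxymethoxy)-5-[(3S,6E)-3,7,11-trimethyldodeca-1,6,10-trien-3-yl]phenyl}boronate | C=C[C@](C)(CC/C=C(\C)CCC=C(C)C)c1cc(B(OC)OC)c(OCOC)c(OCOC)c1 | intermediate
35 | 2,3-bis(methoxymethoxy)-5-[(3S,6E)-3,7,11-trimethyldodeca-1,6,10-trien-3-yl]phenol | C=C[C@](C)(CC/C=C(\C)CCC=C(C)C)c1cc(O)c(OCOC)c(OCOC)c1 | intermediate
36 | 1,2-bis(methoxymethoxy)-3-{2-(methoxymethoxy)-4-[(3R,6E)-3,7,11-trimethyldodeca-1,6,10-trien-3-yl]phenoxy}-5-[(3S,6E)-3,7,11-trimethyldodeca-1,6,10-trien-3-yl]benzene | C=C[C@@](C)(CC/C=C(\C)CCC=C(C)C)c1ccc(Oc2cc([C@](C)(C=C)CC/C=C(\C)CCC=C(C)C)cc(OCOC)c2OCOC)c(OCOC)c1 | intermediate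
37 | 3-{2-hydroxy-4-[(3R,6E)-3,7,11-trimethyldodeca-1,6,10-trien-3-yl]phenoxy}-5-[(3S,6E)-3,7,11-trimethyldodeca-1,6,10-trien-3-yl]benzene-1,2-diol | C=C[C@@](C)(CC/C=C(\C)CCC=C(C)C)c1ccc(Oc2cc([C@](C)(C=C)CC/C=C(\C)CCC=C(C)C)cc(O)c2O)c(O)c1 | target

**Totals**
Total step count: 24. Longest linear sequence: 12 steps (steps 3–12, 23, 24 from 6; equally steps 13–22, 23, 24 from 21).

**Steps most likely to fail**

1. Step 8 (and its mirror-image twin, step 18). The MOM acetal oxygens may bind the Lewis-acidic molybdenum centre and slow or derail the catalyst, the enantiotopic-terminus selection may erode on these oxygenated arenes, or the cyclopropene may oligomerise. The fallback builds the same quaternary carbon by nickel-catalysed asymmetric hydrovinylation of a 1,1-disubstituted vinylarene. It sets out from ketone 7: the lithium enolate (LDA, THF, −78 °C) would be alkylated with geranyl bromide to give (E)-1-[3-(methoxymethoxy)phenyl]-5,9-dimethyldeca-4,8-dien-1-one F1. Wittig methylenation (Ph3PCH3Br, KOtBu, THF) would give 1-(methoxymethoxy)-3-[(5E)-6,10-dimethylundeca-1,5,9-trien-2-yl]benzene F2. Hydrovinylation with ethylene ([Ni(allyl)Br]2, an enantiopure binaphthol-derived phosphoramidite, NaB[3,5-(CF3)2C6H3]4, CH2Cl2, −70 °C) would add hydrogen to the terminal carbon and vinyl to the benzylic carbon and come back to the route at 18. In the ring B series the same three operations with the antipodal ligand would lead from 22 through (E)-1-[3,4-bis(methoxymethoxy)phenyl]-5,9-dimethyldeca-4,8-dien-1-one F3 and 1,2-bis(methoxymethoxy)-4-[(5E)-6,10-dimethylundeca-1,5,9-trien-2-yl]benzene F4 back to the route at 32.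

2. Step 23. C–O bond formation between two electron-rich partners that each carry an ortho alkoxy group may be slow, with protodeiodination of 20 competing. The fallback is an oxidative Chan–Lam coupling. It sets out from 18: lithiation as in step 12 and quenching with B(OMe)3 would give dimethyl {2-(methoxymethoxy)-4-[(3R,6E)-3,7,11-trimethyldodeca-1,6,10-trien-3-yl]phenyl}boronate F5, hydrolysed on aqueous work-up to {2-(methoxymethoxy)-4-[(3R,6E)-3,7,11-trimethyldodeca-1,6,10-trien-3-yl]phenyl}boronic acid F6. F6 would be coupled with phenol 35 under divalent copper (Cu(OAc)2, pyridine, 4 Å molecular sieves, CH2Cl2, air, rt) and come back to the route at 36.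

3. Step 24. Protic acid may trigger cationic cyclisation or methanol addition at the trisubstituted alkenes before all three acetals are gone. The fallback exchanges MOM for silyl under non-protic conditions and then uses fluoride. It sets out from 36: Et3SiOTf and 2,2'-bipyridyl in CH2Cl2 at 0 °C would convert the aryl MOM ethers directly into 1,2-bis(triethylsilyloxy)-3-{2-(triethylsilyloxy)-4-[(3R,6E)-3,7,11-trimethyldodeca-1,6,10-trien-3-yl]phenoxy}-5-[(3S,6E)-3,7,11-trimethyldodeca-1,6,10-trien-3-yl]benzene F7. Bu4NF buffered with AcOH in THF at 0 °C would then come back to the route at 37.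

**Further compounds**
F1 | step 8 | (E)-1-[3-(methoxymethoxy)phenyl]-5,9-dimethyldeca-4,8-dien-1-one | O=C(CC/C=C(\C)CCC=C(C)C)c1cccc(OCOC)c1
F2 | step 8 | 1-(methoxymethoxy)-3-[(5E)-6,10-dimethylundeca-1,5,9-trien-2-yl]benzene | C=C(CC/C=C(\C)CCC=C(C)C)c1cccc(OCOC)c1
F3 | step 8 | (E)-1-[3,4-bis(methoxymethoxy)phenyl]-5,9-dimethyldeca-4,8-dien-1-one | O=C(CC/C=C(\C)CCC=C(C)C)c1ccc(OCOC)c(OCOC)c1
F4 | step 8 | 1,2-bis(methoxymethoxy)-4-[(5E)-6,10-dimethylundeca-1,5,9-trien-2-yl]benzene | C=C(CC/C=C(\C)CCC=C(C)C)c1ccc(OCOC)c(OCOC)c1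
F5 | step 23 | dimethyl {2-(methoxymethoxy)-4-[(3R,6E)-3,7,11-trimethyldodeca-1,6,10-trien-3-yl]phenyl}boronate | C=C[C@@](C)(CC/C=C(\C)CCC=C(C)C)c1ccc(B(OC)OC)c(OCOC)c1
F6 | step 23 | {2-(methoxymethoxy)-4-[(3R,6E)-3,7,11-trimethyldodeca-1,6,10-trien-3-yl]phenyl}boronic acid | C=C[C@@](C)(CC/C=C(\C)CCC=C(C)C)c1ccc(B(O)O)c(OCOC)c1
F7 | step 24 | 1,2-bis(triethylsilyloxy)-3-{2-(triethylsilyloxy)-4-[(3R,6E)-3,7,11-trimethyldodeca-1,6,10-trien-3-yl]phenoxy}-5-[(3S,6E)-3,7,11-trimethyldodeca-1,6,10-trien-3-yl]benzene | C=C[C@@](C)(CC/C=C(\C)CCC=C(C)C)c1ccc(Oc2cc([C@](C)(C=C)CC/C=C(\C)CCC=C(C)C)cc(O[Si](CC)(CC)CC)c2O[Si](CC)(CC)CC)c(O[Si](CC)(CC)CC)c1
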